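| setting | summer | winter | midnight | east | north-east | west | north-west |
|---|---|---|---|---|---|---|---|
| starting material | 0.050 M | 0.025 M | 0.10 M | 0.050 M | 0.050 M | 0.050 M | 0.050 M |
| coupling partner | 0.125 M | 0.125 M | 0.125 M | 0.125 M | 0.125 M | 0.125 M | 0.125 M |
| second reagent | 0.035 M | 0.035 M | 0.035 M | 0.0350 M | 0.0350 M | 0.0350 M | 0.0350 M (fed, over 24.0 h) |
| third reagent | 0.125 M | 0.125 M | 0.125 M | 0.125 M | 0.125 M | 0.125 M | 0.125 M |
| protic impurity | 0.025 M | 0.025 M | 0.025 M | 0.0250 M | 0.0250 M | 0.0250 M | 0.0250 M |
| remark | run made earlier | run made earlier | run made earlier | a single well-mixed tank run continuously and read at steady state, 90.0 h in it on average | a closed flask charged with all of it at once and left for 30 h | a single well-mixed tank run continuously and read at steady state, 30 h in it on average | all but second reagent at the start; second reagent goes in evenly over 24.0 h, the run ends at 30 h |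
| time |  |  |  |  | 30 h |  | 30 h |

| run | time / h | intermediate A / % | product / % |
|---|---|---|---|
| summer | 2.50 | 17.1 | 0.9 |
| summer | 4.00 | 23.2 | 2.2 |
| summer | 6.00 | 26.9 | 5.4 |
| summer | 8.00 | 29.6 | 6.5 |
| summer | 12.0 | 35.0 | 12.9 |
| summer | 20.0 | 29.7 | 25.6 |
| summer | 30.0 | 25.9 | 34.6 |
| winter | 3.00 | 18.7 | 0 |
| winter | 4.00 | 23.2 | 1.5 |
| winter | 6.00 | 29.2 | 2.5 |
| winter | 10.0 | 31.5 | 10.8 |
| winter | 15.0 | 32.2 | 18.7 |
| winter | 25.0 | 25.6 | 34.7 |
| winter | 40.0 | 14.8 | 48.3 |
| midnight | 5.00 | 22.3 | 2.4 |
| midnight | 10.0 | 30.5 | 9.1 |
| midnight | 15.0 | 33.0 | 14.6 |
| midnight | 20.0 | 35.1 | 21.8 |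
| midnight | 25.0 | 35.7 | 23.4 |
| midnight | 30.0 | 36.5 | 25.6 |
| midnight | 40.0 | 39.4 | 29.4 |

(readings scatter by 1 percentage point)

1. the set-up with the highest amount of intermediate A at the outlet or at the end, in percent of the starting material put in ("none" if the first two lie within 2 percentage points) (east / north-east / west / north-west / none)
2. amount of intermediate A at the outlet or at the end, in percent of the starting material put in, east
3. amount of intermediate A at the outlet or at the end, in percent of the starting material put in, north-east
4. amount of intermediate A at the outlet or at the end, in percent of the starting material put in, west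
5. amount of intermediate A at the outlet or at the end, in percent of the starting material put in, north-west

- the stated concentrations are those of everything mixed, before any reaction; amounts are the same in each set-up
- the numbers in the tables scatter by 1 percentage point (one standard deviation)
- the feed brings no volume worth counting
- the earlier runs were made in a closed, stirred flask

Start with the easy step: north-east is the summer recipe in the same closed flask, so its answer is the summer reading at 30.0 h, 25.9%. Add the product read then and you have M, the share that has become intermediate A or passed on through it to product:

M = 60.5%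

I assume that dosing the second reagent leaves M alone and changes only what survives. So I carry the leak rate κ, the fraction of intermediate A passing on to product per hour in the summer run, an average over a stretch in which the second reagent is being spent, so a working figure and not a constant. I read it from the summer product gain between 12.0 h and 30.0 h, divided by the mean intermediate A over that span:

κ = 0.0399 h⁻¹

Intermediate A born at time s then survives as exp(−κE), where E counts hours with the whole dose in, from s to the end T, each taken at the working figure κ. In north-east, E = T − s. In north-west the dose at time t stands at t/t_f of the charge, with its use ignored, so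

E = (t_f − s)(t_f + s)/(2 t_f) + (T − t_f)

As a first guess take s = 6.00 h, when about half of M had appeared. North-west then comes to 30.4%.

The weak link is s. Tested on the closed flask, it gives 23.2%, which is 2.7 percentage points low against a scatter of 1 point. Late-born intermediate A survives better, so I set s from the summer reading itself:

s = T − ln(M/y)/κ = 8.75 h, later than the guess

E = 16.4 h, so north-west = M exp(−κE) = 31.4%

I commit to that, and I have no reckoning of my own for the tanks. The forecast says 20% for east, 26% for north-east, 24% for west and 32% for north-west, so north-west is best: “Dosing keeps agent fresh and delays step 2”.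

The flask gives 32.0% in north-west, above east at 19.6%, north-east at 26.2% and west at 24.2%. At 30.0 h, north-west and north-east each keep 4.30% of the starting material, but north-west holds 28.4% product against 35.3%.

    starting material + protic impurity → quenched substrate (k = 2.48 M⁻¹ h⁻¹)
    second reagent + intermediate A → intermediate B (k = 1.85 M⁻¹ h⁻¹)
    third reagent + intermediate B → product (k = 3.16 M⁻¹ h⁻¹)
    starting material + coupling partner → intermediate A (k = 0.732 M⁻¹ h⁻¹)

Now scale κ to the neighbour flask, which is north-west with 0.014 M of second reagent: M exp(−κE) with κ multiplied by 0.400 gives 46.6%, and that flask holds 49.1%.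

(The numbers in the tables come from a simulation with constants of no real substance, noise included.)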